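**Strategy.** The route rests on disconnecting the C3a–C8a ring-fusion bond of the hydroazulene (azulene numbering: C3 is the isopropyl carbinol, C4 the aroyloxy carbon, C8a the methyl-bearing quaternary carbon). In the key step a cis-decalin triol monomesylate undergoes a pinacol-type 1,2-shift: C8a migrates from the future C4 to the future C3a, so a cyclohexane contracts to the cyclopentane while the cyclohexenone expands to the cycloheptenedione. One operation sets the trans ring fusion, keeps the C3 carbinol and unveils the C4 carbonyl, exploiting the C3–OH/C3a–H/C4–O 1,3-dioxygenated array. The precursor comes from an asymmetric Robinson annulation of 2,5-dimethylcyclohexane-1,4-dione, isopropyl addition and directed dihydroxylation.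

Key step: step 7

Assumption (remark on the chemistry): 2,5-dimethylcyclohexane-1,4-dione (cis/trans mixture) is taken as purchasable; its second methyl-bearing stereocentre is inconsequential because that carbon becomes sp2 in step 3.

Locants in the "Why" lines are those of the compound names given (naphthalene numbering for 7–11, azulene numbering for 12–18).

Step 1
Reactants: 1 2,5-dimethylcyclohexane-1,4-dione (3 equiv); 2 (R)-1-phenylethylamine; 3 methyl vinyl ketone
Product: 6 (2R)-2,5-dimethyl-2-(3-oxobutyl)cyclohexane-1,4-dione, via mono-imine 4 (not isolated), via alkylated imine 5 (not isolated)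
Conditions: 2, TsOH (cat.), toluene, reflux (Dean–Stark); then 3, THF, 25 °C; then 10% aq AcOH, 25 °C
Reagents that add atoms: methyl vinyl ketone (3), CC(=O)C=C; water, O
Why: Asymmetric Michael addition of a chiral imine (d'Angelo type): the more substituted secondary enamine tautomer adds to the enone through a chair-like aza-ene transition state on the face away from the phenyl group, which with the (R)-amine should give the (2R) quaternary carbon; excess symmetric dione keeps the mono-imine dominant.

Step 2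
Reactants: 6 (2R)-2,5-dimethyl-2-(3-oxobutyl)cyclohexane-1,4-dione
Product: 7 (4aR)-4a,7-dimethyl-4,4a,7,8-tetrahydronaphthalene-2,6(3H,5H)-dione
Conditions: TsOH·H2O (0.1 equiv), toluene, reflux (Dean–Stark)
Reagents that add atoms: none
Why: Acid-catalysed intramolecular aldol condensation (second stage of the Robinson annulation): the terminal enol of the side-chain methyl ketone closes the six-membered ring on the carbonyl next to the quaternary carbon and dehydration gives the enone, while the other ring ketone enolises towards its methyl-bearing carbon, which cannot reach the side-chain carbonyl in a small ring; no stereocentre is formed.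

Step 3
Reactants: 7 (4aR)-4a,7-dimethyl-4,4a,7,8-tetrahydronaphthalene-2,6(3H,5H)-dione
Product: 8 (4aR)-4a,7-dimethyl-4,4a-dihydronaphthalene-2,6(3H,5H)-dione
Conditions: IBX (1.5 equiv), DMSO/toluene, 65 °C
Reagents that add atoms: none
Why: IBX dehydrogenation of a saturated ketone through its enol (Nicolaou type): only the C7–C8 bond can be desaturated because C5 is flanked by the quaternary C4a, and this removes the inconsequential C7 stereocentre.

Step 4
Reactants: 8 (4aR)-4a,7-dimethyl-4,4a-dihydronaphthalene-2,6(3H,5H)-dione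
Product: 9 (6R,8aR)-6-hydroxy-3,8a-dimethyl-6-(propan-2-yl)-6,7,8,8a-tetrahydronaphthalen-2(1H)-one
Conditions: i-PrMgCl, anhydrous CeCl3, THF, −78 °C
Reagents that add atoms: isopropylmagnesium chloride, CC(C)[Mg]Cl
Why: Organocerium 1,2-addition (Imamoto conditions) to the less hindered C2 carbonyl of 8 (the C6 carbonyl is flanked by the methyl-bearing alkene carbon and a neopentyl CH2); axial attack on the half-chair from the face opposite the angular methyl should set the carbinol with OH cis to that methyl.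

Step 5
Reactants: 9 (6R,8aR)-6-hydroxy-3,8a-dimethyl-6-(propan-2-yl)-6,7,8,8a-tetrahydronaphthalen-2(1H)-one
Product: 10 (4aR,5S,6R,8aR)-4a,5,6-trihydroxy-3,8a-dimethyl-6-(propan-2-yl)-4a,5,6,7,8,8a-hexahydronaphthalen-2(1H)-one
Conditions: OsO4 (1.05 equiv), TMEDA (1.1 equiv), CH2Cl2, −78 °C; then aq Na2SO3, THF, 50 °C
Reagents that add atoms: osmium tetroxide, O=[Os](=O)(=O)=O; water, O
Why: Hydrogen-bond-directed dihydroxylation (Donohoe OsO4·TMEDA): the reagent is delivered syn to the allylic tertiary hydroxyl onto the γ,δ-alkene (more electron-rich than the α,β-alkene), so both new C–O bonds are cis to the carbinol OH and to the angular methyl, giving the cis-fused all-cis triol.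

Step 6
Reactants: 10 (4aR,5S,6R,8aR)-4a,5,6-trihydroxy-3,8a-dimethyl-6-(propan-2-yl)-4a,5,6,7,8,8a-hexahydronaphthalen-2(1H)-one
Product: 11 (4aR,5S,6R,8aR)-4a,6-dihydroxy-3,8a-dimethyl-2-oxo-6-(propan-2-yl)-1,2,4a,5,6,7,8,8a-octahydronaphthalen-5-yl methanesulfonate
Conditions: MsCl (1.1 equiv), Et3N, CH2Cl2, −20 °C
Reagents that add atoms: methanesulfonyl chloride, CS(Cl)(=O)=O
Why: Sulfene-type mesylation picks the only secondary hydroxyl and leaves the two tertiary ones free; no stereocentre is changed.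

Step 7
Reactants: 11 (4aR,5S,6R,8aR)-4a,6-dihydroxy-3,8a-dimethyl-2-oxo-6-(propan-2-yl)-1,2,4a,5,6,7,8,8a-octahydronaphthalen-5-yl methanesulfonate
Product: 12 (3R,3aR,8aR)-3-hydroxy-6,8a-dimethyl-3-(propan-2-yl)-1,2,3,3a,8,8a-hexahydroazulene-4,7-dione
Conditions: Et3Al (3 equiv), CH2Cl2, −78 → −20 °C; aq Rochelle salt
Reagents that add atoms: none
Why: Et3Al turns both tertiary hydroxyls into aluminium alkoxides and, as Lewis acid on the sulfonate, triggers a concerted pinacol-type (semipinacol, Tsuchihashi–Suzuki) 1,2-shift: the C4a–C8a ring-fusion bond, antiperiplanar to the equatorial C5–OMs bond in the chair with isopropyl equatorial, migrates to C5 while C4a becomes the carbonyl. The closest known reaction type is the pinacol-type rearrangement of decalin vicinal-diol monosulfonates to hydroazulenones. Both product rings arise from this single 1,2-alkyl shift, not from a cyclisation: the six-membered ring C4a–C5–C6–C7–C8–C8a contracts to the cyclopentane by expelling C4a as the ketone, and the cyclohexenone ring expands by one carbon to the cycloheptenedione. The new ring-fusion CH forms with inversion at the mesylate carbon and retention at the migrating quaternary carbon, which converts the all-cis triol into the trans ring fusion with H cis to the isopropyl group; the isopropyl carbinol is untouched. The step needs migration of C8a (pushed by the ring-fusion alkoxide) and not of C7 (pushed by the C6 alkoxide), which the much higher migratory aptitude of a quaternary carbon over a CH2 should secure; E2 and epoxide formation are excluded because no H or O is antiperiplanar to the equatorial mesylate. The aluminium aldolate chelate should protect the β-hydroxy ketone from retro-aldol and dehydration until the quench.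

Step 8
Reactants: 12 (3R,3aR,8aR)-3-hydroxy-6,8a-dimethyl-3-(propan-2-yl)-1,2,3,3a,8,8a-hexahydroazulene-4,7-dione
Product: 13 (3R,3aS,4S,8aR)-3,4-dihydroxy-6,8a-dimethyl-3-(propan-2-yl)-2,3,3a,4,8,8a-hexahydroazulen-7(1H)-one
Conditions: Me4NBH(OAc)3 (5 equiv), MeCN/AcOH (1:1), −30 °C
Reagents that add atoms: none
Why: Hydroxyl-directed reduction of a β-hydroxy ketone (Evans–Saksena): the borohydride bound to the C3 oxygen delivers hydride intramolecularly to C4 from the face carrying that oxygen, which should give the 4S alcohol (anti 1,3-diol) and leave the undirected C7 carbonyl alone.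

Step 9
Reactants: 13 (3R,3aS,4S,8aR)-3,4-dihydroxy-6,8a-dimethyl-3-(propan-2-yl)-2,3,3a,4,8,8a-hexahydroazulen-7(1H)-one; 14 4-acetoxybenzoyl chloride
Product: 15 (3R,3aS,4S,8aR)-3-hydroxy-6,8a-dimethyl-7-oxo-3-(propan-2-yl)-1,2,3,3a,4,7,8,8a-octahydroazulen-4-yl 4-(acetyloxy)benzoate
Conditions: pyridine, DMAP (cat.), CH2Cl2, 0 → 25 °C
Reagents that add atoms: 4-acetoxybenzoyl chloride (14), CC(=O)Oc1ccc(cc1)C(Cl)=O
Why: Nucleophilic-catalysed acylation of the secondary allylic alcohol; the hindered tertiary alcohol should not react and no stereocentre is touched.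

Step 10
Reactants: 15 (3R,3aS,4S,8aR)-3-hydroxy-6,8a-dimethyl-7-oxo-3-(propan-2-yl)-1,2,3,3a,4,7,8,8a-octahydroazulen-4-yl 4-(acetyloxy)benzoate
Product: 16 (3R,3aS,4S,7S,8aR)-3,7-dihydroxy-6,8a-dimethyl-3-(propan-2-yl)-1,2,3,3a,4,7,8,8a-octahydroazulen-4-yl 4-(acetyloxy)benzoate
Conditions: (R)-2-methyl-CBS-oxazaborolidine (1 equiv), BH3·SMe2, THF, −30 °C; MeOH quench
Reagents that add atoms: none
Why: Corey–Bakshi–Shibata reduction of the α-methyl enone under reagent control: with the methyl-bearing alkenyl carbon as the large group the (R)-catalyst should give the 7S allylic alcohol (cis to the C4 ester), and the esters are not reduced at this temperature.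

Step 11
Reactants: 16 (3R,3aS,4S,7S,8aR)-3,7-dihydroxy-6,8a-dimethyl-3-(propan-2-yl)-1,2,3,3a,4,7,8,8a-octahydroazulen-4-yl 4-(acetyloxy)benzoate
Product: 17 (3R,3aS,4S,7S,8aR)-7-(acetyloxy)-3-hydroxy-6,8a-dimethyl-3-(propan-2-yl)-1,2,3,3a,4,7,8,8a-octahydroazulen-4-yl 4-(acetyloxy)benzoate
Conditions: Ac2O, pyridine, DMAP (cat.), CH2Cl2, 0 °C
Reagents that add atoms: acetic anhydride, CC(=O)OC(C)=O
Why: Acetylation of the secondary allylic alcohol with retention; the tertiary alcohol should stay free under these short, cold conditions.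

Step 12
Reactants: 17 (3R,3aS,4S,7S,8aR)-7-(acetyloxy)-3-hydroxy-6,8a-dimethyl-3-(propan-2-yl)-1,2,3,3a,4,7,8,8a-octahydroazulen-4-yl 4-(acetyloxy)benzoate
Product: 18 (3R,3aS,4S,7S,8aR)-7-(acetyloxy)-3-hydroxy-6,8a-dimethyl-3-(propan-2-yl)-1,2,3,3a,4,7,8,8a-octahydroazulen-4-yl 4-hydroxybenzoate
Conditions: pyrrolidine (1.5 equiv), CH2Cl2, 0 °C
Reagents that add atoms: none
Why: Chemoselective aminolysis of the aryl acetate (phenoxide leaving group), which should be far faster than attack on the alkyl acetate or the benzoate ester.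

**Compound list**

1 | 2,5-dimethylcyclohexane-1,4-dione (cis/trans mixture) | CC1CC(=O)C(C)CC1=O | starting material
2 | (R)-1-phenylethylamine | C[C@@H](N)c1ccccc1 | starting material
3 | methyl vinyl ketone (but-3-en-2-one) | CC(=O)C=C | starting material
4 | mono-imine: 2,5-dimethyl-4-{[(1R)-1-phenylethyl]imino}cyclohexan-1-one | CC1CC(=O)C(C)CC1=N[C@H](C)c1ccccc1 | intermediate (not isolated)
5 | alkylated imine: (3R)-3,6-dimethyl-3-(3-oxobutyl)-4-{[(1R)-1-phenylethyl]imino}cyclohexan-1-one | CC(=O)CC[C@]1(C)CC(=O)C(C)CC1=N[C@H](C)c1ccccc1 | intermediate (not isolated)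
6 | (2R)-2,5-dimethyl-2-(3-oxobutyl)cyclohexane-1,4-dione (epimers at C5) | CC(=O)CC[C@]1(C)CC(=O)C(C)CC1=O | intermediate
7 | (4aR)-4a,7-dimethyl-4,4a,7,8-tetrahydronaphthalene-2,6(3H,5H)-dione (epimers at C7) | O=C1C[C@@]2(C)CCC(=O)C=C2CC1C | intermediate
8 | (4aR)-4a,7-dimethyl-4,4a-dihydronaphthalene-2,6(3H,5H)-dione | O=C1C[C@@]2(C)CCC(=O)C=C2C=C1C | intermediate
9 | (6R,8aR)-6-hydroxy-3,8a-dimethyl-6-(propan-2-yl)-6,7,8,8a-tetrahydronaphthalen-2(1H)-one (OH cis to the angular methyl) | O=C1C[C@@]2(C)CC[C@@](O)(C(C)C)C=C2C=C1C | intermediate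
10 | (4aR,5S,6R,8aR)-4a,5,6-trihydroxy-3,8a-dimethyl-6-(propan-2-yl)-4a,5,6,7,8,8a-hexahydronaphthalen-2(1H)-one (cis-decalin, three OH cis to the angular methyl) | O=C1C[C@@]2(C)CC[C@@](O)(C(C)C)[C@H](O)[C@@]2(O)C=C1C | intermediate
11 | (4aR,5S,6R,8aR)-4a,6-dihydroxy-3,8a-dimethyl-2-oxo-6-(propan-2-yl)-1,2,4a,5,6,7,8,8a-octahydronaphthalen-5-yl methanesulfonate | O=C1C[C@@]2(C)CC[C@@](O)(C(C)C)[C@H](OS(C)(=O)=O)[C@@]2(O)C=C1C | intermediate
12 | (3R,3aR,8aR)-3-hydroxy-6,8a-dimethyl-3-(propan-2-yl)-1,2,3,3a,8,8a-hexahydroazulene-4,7-dione (trans-fused) | O=C1C[C@@]2(C)CC[C@@](O)(C(C)C)[C@@H]2C(=O)C=C1C | intermediate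
13 | (3R,3aS,4S,8aR)-3,4-dihydroxy-6,8a-dimethyl-3-(propan-2-yl)-2,3,3a,4,8,8a-hexahydroazulen-7(1H)-one | O=C1C[C@@]2(C)CC[C@@](O)(C(C)C)[C@@H]2[C@@H](O)C=C1C | intermediate
14 | 4-acetoxybenzoyl chloride | CC(=O)Oc1ccc(cc1)C(Cl)=O | starting material
15 | (3R,3aS,4S,8aR)-3-hydroxy-6,8a-dimethyl-7-oxo-3-(propan-2-yl)-1,2,3,3a,4,7,8,8a-octahydroazulen-4-yl 4-(acetyloxy)benzoate | O=C1C[C@@]2(C)CC[C@@](O)(C(C)C)[C@@H]2[C@@H](OC(=O)c2ccc(OC(C)=O)cc2)C=C1C | intermediate
16 | (3R,3aS,4S,7S,8aR)-3,7-dihydroxy-6,8a-dimethyl-3-(propan-2-yl)-1,2,3,3a,4,7,8,8a-octahydroazulen-4-yl 4-(acetyloxy)benzoate | O[C@H]1C[C@@]2(C)CC[C@@](O)(C(C)C)[C@@H]2[C@@H](OC(=O)c2ccc(OC(C)=O)cc2)C=C1C | intermediate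
17 | (3R,3aS,4S,7S,8aR)-7-(acetyloxy)-3-hydroxy-6,8a-dimethyl-3-(propan-2-yl)-1,2,3,3a,4,7,8,8a-octahydroazulen-4-yl 4-(acetyloxy)benzoate | CC(=O)O[C@H]1C[C@@]2(C)CC[C@@](O)(C(C)C)[C@@H]2[C@@H](OC(=O)c2ccc(OC(C)=O)cc2)C=C1C | intermediate
18 | (3R,3aS,4S,7S,8aR)-7-(acetyloxy)-3-hydroxy-6,8a-dimethyl-3-(propan-2-yl)-1,2,3,3a,4,7,8,8a-octahydroazulen-4-yl 4-hydroxybenzoate | CC(=O)O[C@H]1C[C@@]2(C)CC[C@@](O)(C(C)C)[C@@H]2[C@@H](OC(=O)c2ccc(O)cc2)C=C1C | target

**Step count.** Total steps: 12. Longest linear sequence: 12 steps (1 → 18).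

**Steps most likely to fail**

1. Step 7 (key step). The aluminium alkoxide at C6 may compete and drive migration of the C6–C7 ring bond instead (contraction to an isobutyryl cyclopentane), or the aluminium aldolate may suffer retro-aldol or β-elimination before the quench. The fallback removes the push from the C6 oxygen by protecting it before the diol is made. It sets out from 9. Silylation with TESOTf and 2,6-lutidine gives triethylsilyl ether F1. Woodward cis-hydroxylation (I2, AgOAc, AcOH, then wet AcOH) places the iodonium on the face away from the angular methyl and the silyloxy group, so the acetoxonium ion and water deliver both oxygens on the methyl face to give cis-hydroxy acetate F2. Methanolysis (K2CO3, MeOH) gives silylated cis-diol F3, and MsCl/Et3N gives silylated mesylate F4. Et3Al as in step 7, now with only the ring-fusion alkoxide available, should give silylated hydroazulenedione F5. HF·pyridine then returns to 12.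

2. Step 5. The reagent may approach the hindered, dienone-conjugated alkene from the face opposite the angular methyl despite the hydrogen bond, or add too slowly. The fallback sets out from 9 and uses a Woodward cis-hydroxylation (I2, AgOAc, AcOH, then water). Here the iodonium ion forms on the open face and both oxygens enter from the methyl face through the acetoxonium ion, so the steric preference works for the required isomer. This gives hydroxy acetate F6, and K2CO3/MeOH returns to 10.

3. Step 3. Over-oxidation (further desaturation of the enone ring) or incomplete conversion with IBX may occur. The fallback sets out from 7 and replaces direct dehydrogenation by halogenation–elimination. Acid-mediated α-bromination at the methyl-bearing α-carbon (pyridinium tribromide, AcOH) gives bromo ketone F7, and dehydrobromination (Li2CO3, LiBr, DMF, 120 °C) returns to 8.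

**Further compounds**

F1 | step 7 | (6R,8aR)-3,8a-dimethyl-6-(propan-2-yl)-6-(triethylsilyloxy)-6,7,8,8a-tetrahydronaphthalen-2(1H)-one | O=C1C[C@@]2(C)CC[C@@](O[Si](CC)(CC)CC)(C(C)C)C=C2C=C1C
F2 | step 7 | (4aR,5R,6R,8aR)-4a-hydroxy-3,8a-dimethyl-2-oxo-6-(propan-2-yl)-6-(triethylsilyloxy)-1,2,4a,5,6,7,8,8a-octahydronaphthalen-5-yl acetate | O=C1C[C@@]2(C)CC[C@@](O[Si](CC)(CC)CC)(C(C)C)[C@H](OC(C)=O)[C@@]2(O)C=C1C
F3 | step 7 | (4aR,5R,6R,8aR)-4a,5-dihydroxy-3,8a-dimethyl-6-(propan-2-yl)-6-(triethylsilyloxy)-4a,5,6,7,8,8a-hexahydronaphthalen-2(1H)-one | O=C1C[C@@]2(C)CC[C@@](O[Si](CC)(CC)CC)(C(C)C)[C@H](O)[C@@]2(O)C=C1C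
F4 | step 7 | (4aR,5R,6R,8aR)-4a-hydroxy-3,8a-dimethyl-2-oxo-6-(propan-2-yl)-6-(triethylsilyloxy)-1,2,4a,5,6,7,8,8a-octahydronaphthalen-5-yl methanesulfonate | O=C1C[C@@]2(C)CC[C@@](O[Si](CC)(CC)CC)(C(C)C)[C@H](OS(C)(=O)=O)[C@@]2(O)C=C1C
F5 | step 7 | (3R,3aR,8aR)-6,8a-dimethyl-3-(propan-2-yl)-3-(triethylsilyloxy)-1,2,3,3a,8,8a-hexahydroazulene-4,7-dione | O=C1C[C@@]2(C)CC[C@@](O[Si](CC)(CC)CC)(C(C)C)[C@@H]2C(=O)C=C1C
F6 | step 5 | (4aR,5S,6R,8aR)-4a,6-dihydroxy-3,8a-dimethyl-2-oxo-6-(propan-2-yl)-1,2,4a,5,6,7,8,8a-octahydronaphthalen-5-yl acetate | O=C1C[C@@]2(C)CC[C@@](O)(C(C)C)[C@H](OC(C)=O)[C@@]2(O)C=C1C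
F7 | step 3 | (4aR)-7-bromo-4a,7-dimethyl-4,4a,7,8-tetrahydronaphthalene-2,6(3H,5H)-dione | O=C1C[C@@]2(C)CCC(=O)C=C2CC1(C)Br
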